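The flavone is cut at C4a–C4 and C4–C3, so that the C4 carbonyl of ring C is supplied by carbon monoxide. The feature exploited is that C4a of ring A is flanked by the oxygen-bearing carbons C5 and C8a and is tied to C3 only through this one-carbon bridge. One palladium-catalysed carbonylative acylation joins a ring A iodide, CO and the enolate of a ring B α-methoxy ketone to an open 1,3-diketone that holds every skeletal carbon. The iodide carries unlike groups on its two ortho oxygens, MOM on the future O1 and benzyl on the future 5-OH, so acid closes ring C in one direction only and hydrogenolysis ends the route.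

Key step: step 7

Remark on the design: with four methyl ethers on ring A, the two oxygens beside C4a could be told apart only after the coupling, by a Lewis acid. That acid would also meet the 2'-methoxy group (ortho to the other carbonyl), the crowded 8-methoxy group and the benzyl ether. The distinction is therefore built into the iodide before the key step, and no methyl ether is ever cleaved.

Assumption: 3-hydroxy-4,5-dimethoxybenzaldehyde, 4-bromo-3-methoxyphenol and N,2-dimethoxy-N-methylacetamide are taken as catalogue chemicals.

Remark on stereochemistry: the target has no stereocentre. The centres that appear on the way are racemic and are erased again.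

Step 1
Reactants: 1 3-hydroxy-4,5-dimethoxybenzaldehyde
Product: 2 3,4-dimethoxy-5-(methoxymethoxy)benzaldehyde
Conditions: MOMCl, K2CO3, acetone, rt
Reagents that add atoms: chloromethyl methyl ether (MOMCl), COCCl
Why: Williamson-type O-alkylation of the single phenol with the reactive α-chloro ether gives the MOM acetal, which marks this oxygen as the future O1 and tolerates every basic step that follows.

Step 2
Reactants: 2 3,4-dimethoxy-5-(methoxymethoxy)benzaldehyde
Product: 4 3,4-dimethoxy-5-(methoxymethoxy)phenol, via aryl formate 3 (not isolated)
Conditions: mCPBA, CH2Cl2, 0 °C → rt; aq NaHCO3 wash; then K2CO3 (cat.), MeOH, rt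
Reagents that add atoms: 3-chloroperbenzoic acid (mCPBA), OOC(=O)c1cccc(Cl)c1
Why: Baeyer–Villiger oxidation in which the electron-rich trialkoxyaryl group migrates in preference to hydride, as for 3,4,5-trimethoxybenzaldehyde, followed by base-catalysed methanolysis of the formate under conditions that leave the MOM acetal alone.

Step 3
Reactants: 4 3,4-dimethoxy-5-(methoxymethoxy)phenol
Product: 5 5-(benzyloxy)-1,2-dimethoxy-3-(methoxymethoxy)benzene
Conditions: BnBr, K2CO3, DMF, rt
Reagents that add atoms: benzyl bromide, BrCc1ccccc1
Why: Williamson ether synthesis on the only free phenol places a hydrogenolysable group on the oxygen that becomes the 5-hydroxyl, so the two oxygens that will flank C4a now differ.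

Step 4
Reactants: 5 5-(benzyloxy)-1,2-dimethoxy-3-(methoxymethoxy)benzene
Product: 7 1-(benzyloxy)-2-iodo-4,5-dimethoxy-3-(methoxymethoxy)benzene, via aryllithium 6 (not isolated)
Conditions: n-BuLi, THF, −20 → 0 °C; then I2, THF, −78 °C → rt
Reagents that add atoms: iodine, II
Why: Directed ortho-metalation: the C–H between OMOM and OBn is the only free position next to the chelating MOM acetal and is flanked by two ether oxygens, so n-BuLi should deprotonate there faster than at the C–H between OBn and OMe or at the benzylic CH2, and iodine traps the aryllithium.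

Step 5
Reactants: 8 4-bromo-3-methoxyphenol
Product: 9 4-(benzyloxy)-1-bromo-2-methoxybenzene
Conditions: BnBr, K2CO3, DMF, rt
Reagents that add atoms: benzyl bromide, BrCc1ccccc1
Why: Williamson ether synthesis masks the future 4'-hydroxyl as a benzyl ether that withstands organolithium, enolate and mild acid conditions and leaves together with the ring A benzyl group.

Step 6
Reactants: 9 4-(benzyloxy)-1-bromo-2-methoxybenzene; 10 N,2-dimethoxy-N-methylacetamide
Product: 13 1-[4-(benzyloxy)-2-methoxyphenyl]-2-methoxyethan-1-one, via aryllithium 11 (not isolated), via tetrahedral lithium adduct 12 (not isolated)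
Conditions: n-BuLi, THF, −78 °C; then 10, −78 → 0 °C; aq NH4Cl
Reagents that add atoms: N,2-dimethoxy-N-methylacetamide (10), COCC(=O)N(C)OC
Why: Bromine–lithium exchange at low temperature followed by the Weinreb ketone synthesis, in which the chelated tetrahedral adduct survives until the quench and so stops the addition at the ketone.

Step 7
Reactants: 7 1-(benzyloxy)-2-iodo-4,5-dimethoxy-3-(methoxymethoxy)benzene; 13 1-[4-(benzyloxy)-2-methoxyphenyl]-2-methoxyethan-1-one; 14 carbon monoxide
Product: 16 1-[4-(benzyloxy)-2-methoxyphenyl]-3-[6-(benzyloxy)-3,4-dimethoxy-2-(methoxymethoxy)phenyl]-2-methoxypropane-1,3-dione (racemic), via sodium enolate 15 (not isolated)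
Conditions: 13 (2 equiv), NaN(SiMe3)2 (2 equiv), THF, 0 °C; then 7, Pd(dba)2 (5 mol %), Xantphos (6 mol %), CO (5 bar), THF, 70 °C; aq NH4Cl
Reagents that add atoms: carbon monoxide (14), [C-]#[O+]
Why: Zerovalent palladium inserts into the C–I bond of 7, carbon monoxide migrates into the aryl–palladium bond to give the aroyl–palladium iodide, enolate 15 replaces iodide and reductive elimination at carbon releases the diketone, so that C4a–C4 and C4–C3 are both made in one operation. The closest known reaction type is the palladium-catalysed carbonylative α-arylation of aryl alkyl ketones with aryl iodides to 1,3-diketones, applied here to a doubly ortho-alkoxylated iodide and an α-methoxy ketone. No ring is closed, and the one new stereocentre (the future C3) is formed racemic, stays enolisable and disappears in step 8, so it needs no control. The step needs carbon monoxide uptake ahead of direct aryl–enolate coupling and C- ahead of O-acylation: the two ortho alkoxy groups of 7 retard the direct coupling while insertion moves the crowded ring one atom away from the metal, and the wide bite angle of Xantphos together with a few bar of carbon monoxide holds the catalyst on the acyl pathway. Regiochemistry is not at stake, since 13 can enolise on one side only and 7 has a single C–I bond. The second equivalent of 15 deprotonates the more acidic product, which shields it from further acylation and from retro-Claisen cleavage and leaves no free amide base to attack the aroyl–palladium species.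

Step 8
Reactants: 16 1-[4-(benzyloxy)-2-methoxyphenyl]-3-[6-(benzyloxy)-3,4-dimethoxy-2-(methoxymethoxy)phenyl]-2-methoxypropane-1,3-dione
Product: 19 5-(benzyloxy)-2-[4-(benzyloxy)-2-methoxyphenyl]-3,7,8-trimethoxy-4H-chromen-4-one, via free phenol 17 (not isolated), via cyclic hemiketal 18 (not isolated)
Conditions: HCl (1.25 M in MeOH, cat.), THF, 50 °C
Reagents that add atoms: none
Why: Acid-catalysed transacetalisation removes the MOM group, and the only phenol thus freed adds to the ring B carbonyl and loses water (the cyclodehydration that ends a Baker–Venkataraman flavone synthesis), so O1–C2 can form in one direction only while both benzyl ethers stay in place.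

Step 9
Reactants: 19 5-(benzyloxy)-2-[4-(benzyloxy)-2-methoxyphenyl]-3,7,8-trimethoxy-4H-chromen-4-one
Product: 20 5,4'-dihydroxy-3,7,8,2'-tetramethoxyflavone
Conditions: H2 (1 atm), Pd/C (10 wt %), EtOAc–MeOH, rt
Reagents that add atoms: none
Why: Catalytic hydrogenolysis cleaves both aryl benzyl ethers under neutral conditions that spare the four methyl ethers and the tetrasubstituted C2–C3 double bond and give no opening for an acid-induced Wessely–Moser isomerisation of the 5-hydroxy-7,8-dimethoxy pattern.

Compound list
1 | 3-hydroxy-4,5-dimethoxybenzaldehyde | O=Cc1cc(O)c(OC)c(OC)c1 | starting material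
2 | 3,4-dimethoxy-5-(methoxymethoxy)benzaldehyde | O=Cc1cc(OCOC)c(OC)c(OC)c1 | intermediate
3 | 3,4-dimethoxy-5-(methoxymethoxy)phenyl formate (not isolated) | O=COc1cc(OCOC)c(OC)c(OC)c1 | intermediate
4 | 3,4-dimethoxy-5-(methoxymethoxy)phenol | Oc1cc(OCOC)c(OC)c(OC)c1 | intermediate
5 | 5-(benzyloxy)-1,2-dimethoxy-3-(methoxymethoxy)benzene | COCOc1cc(OCc2ccccc2)cc(OC)c1OC | intermediate
6 | [6-(benzyloxy)-3,4-dimethoxy-2-(methoxymethoxy)phenyl]lithium (not isolated) | [Li]c1c(OCOC)c(OC)c(OC)cc1OCc1ccccc1 | intermediate
7 | 1-(benzyloxy)-2-iodo-4,5-dimethoxy-3-(methoxymethoxy)benzene | Ic1c(OCOC)c(OC)c(OC)cc1OCc1ccccc1 | intermediate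
8 | 4-bromo-3-methoxyphenol | COc1cc(O)ccc1Br | starting material
9 | 4-(benzyloxy)-1-bromo-2-methoxybenzene | COc1cc(OCc2ccccc2)ccc1Br | intermediate
10 | N,2-dimethoxy-N-methylacetamide | COCC(=O)N(C)OC | starting material
11 | [4-(benzyloxy)-2-methoxyphenyl]lithium (not isolated) | [Li]c1ccc(OCc2ccccc2)cc1OC | intermediate
12 | lithium alkoxide adduct of 11 to the carbonyl group of 10, racemic (not isolated) | [Li+].[O-]C(COC)(N(C)OC)c1ccc(OCc2ccccc2)cc1OC | intermediate
13 | 1-[4-(benzyloxy)-2-methoxyphenyl]-2-methoxyethan-1-one | COCC(=O)c1ccc(OCc2ccccc2)cc1OC | intermediate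
14 | carbon monoxide | [C-]#[O+] | starting material
15 | sodium (Z)-enolate of 13, sodium chelated by the enolate and methoxy oxygens (not isolated) | [Na+].[O-]/C(=C\OC)c1ccc(OCc2ccccc2)cc1OC | intermediate
16 | 1-[4-(benzyloxy)-2-methoxyphenyl]-3-[6-(benzyloxy)-3,4-dimethoxy-2-(methoxymethoxy)phenyl]-2-methoxypropane-1,3-dione, racemic and enolisable | COCOc1c(OC)c(OC)cc(OCc2ccccc2)c1C(=O)C(OC)C(=O)c1ccc(OCc2ccccc2)cc1OC | intermediate
17 | 1-[4-(benzyloxy)-2-methoxyphenyl]-3-[6-(benzyloxy)-2-hydroxy-3,4-dimethoxyphenyl]-2-methoxypropane-1,3-dione, racemic (not isolated) | Oc1c(OC)c(OC)cc(OCc2ccccc2)c1C(=O)C(OC)C(=O)c1ccc(OCc2ccccc2)cc1OC | intermediate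
18 | 5-(benzyloxy)-2-[4-(benzyloxy)-2-methoxyphenyl]-2-hydroxy-3,7,8-trimethoxychroman-4-one, mixture of racemic diastereomers at C2 and C3 (not isolated) | COc1cc(OCc2ccccc2)ccc1C1(O)Oc2c(OC)c(OC)cc(OCc3ccccc3)c2C(=O)C1OC | intermediate
19 | 5-(benzyloxy)-2-[4-(benzyloxy)-2-methoxyphenyl]-3,7,8-trimethoxy-4H-chromen-4-one | COc1cc(OCc2ccccc2)ccc1-c1oc2c(OC)c(OC)cc(OCc3ccccc3)c2c(=O)c1OC | intermediate
20 | 5,4'-dihydroxy-3,7,8,2'-tetramethoxyflavone | COc1cc(O)ccc1-c1oc2c(OC)c(OC)cc(O)c2c(=O)c1OC | target

Total step count: 9
Longest linear sequence: 7 steps (steps 1, 2, 3, 4, 7, 8, 9)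

Steps most likely to fail

Step 7. The hindered aroyl–palladium intermediate may be captured too slowly by the trisubstituted enolate. Coupling without carbon monoxide uptake, acylation at the enolate oxygen or plain reduction of the C–I bond could then take over. The fallback uses no palladium, and C4 then comes from carbon dioxide. It sets out from 5, whose aryllithium 6, made as in step 4, is quenched with CO2 (THF, −78 °C, citric acid work-up) to give 6-(benzyloxy)-3,4-dimethoxy-2-(methoxymethoxy)benzoic acid F1. 1,1'-Carbonyldiimidazole in THF converts this under neutral conditions into [6-(benzyloxy)-3,4-dimethoxy-2-(methoxymethoxy)phenyl](1H-imidazol-1-yl)methanone F2. A crossed Claisen C-acylation of sodium enolate 15 (two equivalents, THF, −78 °C → rt) with this acyl imidazole comes back to the route at 16.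

Step 4. Deprotonation may stray to the ring C–H between OBn and OMe, or to the benzylic CH2 followed by Wittig rearrangement. The fallback is electrophilic instead of anionic, and iodine enters before any benzyl group is present. It sets out from 1, which ICl and pyridine in dioxane should iodinate next to the free hydroxyl, between OH and CHO. The analogy is the 2-halogenation of isovanillin, and the other free site is screened by the in-plane methyl of the 5-methoxy group. This gives 3-hydroxy-2-iodo-4,5-dimethoxybenzaldehyde F3. MOMCl and K2CO3 then give 2-iodo-4,5-dimethoxy-3-(methoxymethoxy)benzaldehyde F4. Baeyer–Villiger oxidation with mCPBA buffered by NaHCO3 (an acid-free medium disfavours oxidation at iodine) leads through 2-iodo-4,5-dimethoxy-3-(methoxymethoxy)phenyl formate F5. Methanolysis gives 2-iodo-4,5-dimethoxy-3-(methoxymethoxy)phenol F6. Benzylation (BnBr, K2CO3, DMF) comes back to the route at 7.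

Step 8. In warm acidic methanol three things may go wrong:
- retro-Claisen cleavage of the crowded diketone by the solvent;
- early loss of the benzyl group on the C5 oxygen, which would open a second direction of ring closure;
- a stall at the hemiketal stage.

The fallback splits the step into two separate operations without a nucleophilic solvent. It sets out from 16. NaHSO4 on SiO2 in CH2Cl2 at rt removes only the phenolic MOM group, and phenol 17 is isolated in equilibrium with hemiketal 18. Water is then driven off azeotropically (pyridinium p-toluenesulfonate, toluene, Dean–Stark trap), which comes back to the route at 19. No new compound is made.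

Further compounds
F1 | step 7 | 6-(benzyloxy)-3,4-dimethoxy-2-(methoxymethoxy)benzoic acid | OC(=O)c1c(OCOC)c(OC)c(OC)cc1OCc1ccccc1
F2 | step 7 | [6-(benzyloxy)-3,4-dimethoxy-2-(methoxymethoxy)phenyl](1H-imidazol-1-yl)methanone | O=C(n1ccnc1)c1c(OCOC)c(OC)c(OC)cc1OCc1ccccc1
F3 | step 4 | 3-hydroxy-2-iodo-4,5-dimethoxybenzaldehyde | O=Cc1cc(OC)c(OC)c(O)c1I
F4 | step 4 | 2-iodo-4,5-dimethoxy-3-(methoxymethoxy)benzaldehyde | O=Cc1cc(OC)c(OC)c(OCOC)c1I
F5 | step 4 | 2-iodo-4,5-dimethoxy-3-(methoxymethoxy)phenyl formate | O=COc1cc(OC)c(OC)c(OCOC)c1I
F6 | step 4 | 2-iodo-4,5-dimethoxy-3-(methoxymethoxy)phenol | Oc1cc(OC)c(OC)c(OCOC)c1I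
F0 | step 8 | none | none
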